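**Retrosynthetic overview**

1. The route rests on ring A. The free C6–OH is para to C8a and sits between the C5 and C7 methoxy groups, so two-electron oxidation of this one phenol makes C8a the only hydrogen-bearing electrophilic ring carbon.
2. O1–C8a is cut last (ring C, the only ring made; rings A and B are bought). The target comes from the open (S)-β-hydroxy ketone by anodic dehydrogenative etherification, with the C2–O bond left intact.
3. C4–C4a: the β-hydroxy ketone comes from the aryllithium of silylated 3-bromo-2,6-dimethoxyphenol (two steps from 2,6-dimethoxyphenol) and a silyl-protected (S)-β-hydroxy Weinreb amide.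
4. C2 stereocentre: Noyori hydrogenation of ethyl 3-(3,4-dimethoxyphenyl)-3-oxopropanoate.

Key step: step 8

**Remarks on the chemistry**

- Flavanone locants are used throughout (O1, C2, C3, C4, C4a, C5–C8, C8a). Ring A is the benzo ring, ring B the 3,4-dimethoxyphenyl ring, ring C the pyranone ring.
- The target is 2S. The carbinol of the open precursor carries the same descriptor S, because the ranking O > aryl > CH2 > H and the spatial arrangement do not change on ring closure.
- Neat hexafluoroisopropanol could ionise the electron-rich benzylic carbinol and the benzylic C2–O1 bond of the product. The electrolyte is therefore diluted with CH2Cl2 and buffered with 2,6-lutidine.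

**Route**

Step 1
Reactants: 1 2,6-dimethoxyphenol
Product: 2 tert-butyl(2,6-dimethoxyphenoxy)dimethylsilane
Conditions: TBSCl (1.2 equiv), imidazole (2.5 equiv), DMF, 23 °C
Reagents that add atoms: tert-butyldimethylsilyl chloride, CC(C)(C)[Si](C)(C)Cl
Why: Silyl ether formation masks the acidic phenol for the later lithiation and leaves a bulky oxygen substituent that is twisted out of conjugation between the two methoxy groups.

Step 2
Reactants: 2 tert-butyl(2,6-dimethoxyphenoxy)dimethylsilane
Product: 3 (3-bromo-2,6-dimethoxyphenoxy)(tert-butyl)dimethylsilane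
Conditions: NBS (1.0 equiv), MeCN, 0 °C to 23 °C
Reagents that add atoms: N-bromosuccinimide, O=C1CCC(=O)N1Br
Why: Electrophilic aromatic bromination should go to C3, para to one methoxy group and ortho to the other, as it does in 1,2,3-trimethoxybenzene, because the central silyloxy group is a poor donor when twisted.

Step 3
Reactants: 4 ethyl 3-(3,4-dimethoxyphenyl)-3-oxopropanoate
Product: 5 ethyl (S)-3-(3,4-dimethoxyphenyl)-3-hydroxypropanoate
Conditions: H2 (30 bar), [RuCl(p-cymene)((R)-SEGPHOS)]Cl (0.5 mol %), EtOH, 80 °C
Reagents that add atoms: none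
Why: Noyori asymmetric hydrogenation of a β-keto ester reduces the ketone inside a ruthenium–ester chelate, and the (R)-configured biaryl bisphosphine should deliver hydride to the face that gives the S carbinol (S here because the aryl group outranks CH2CO2Et), the sense and level of induction being checked by chiral HPLC before the material is carried on.

Step 4
Reactants: 5 ethyl (S)-3-(3,4-dimethoxyphenyl)-3-hydroxypropanoate; 6 N,O-dimethylhydroxylamine hydrochloride
Product: 7 (S)-3-(3,4-dimethoxyphenyl)-3-hydroxy-N-methoxy-N-methylpropanamide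
Conditions: 6 (1.6 equiv), iPrMgCl (4.2 equiv), THF, −20 °C to 0 °C; aq. NH4Cl
Reagents that add atoms: N,O-dimethylhydroxylamine hydrochloride (compound 6), Cl.CNOC
Why: Direct aminolysis of the ester by the chloromagnesium amide of N,O-dimethylhydroxylamine (Weinreb amide formation) leaves the stereocentre untouched, the free hydroxyl only consuming one further equivalent of the Grignard base.

Step 5
Reactants: 7 (S)-3-(3,4-dimethoxyphenyl)-3-hydroxy-N-methoxy-N-methylpropanamide
Product: 8 (S)-3-[(tert-butyldimethylsilyl)oxy]-3-(3,4-dimethoxyphenyl)-N-methoxy-N-methylpropanamide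
Conditions: TBSCl (1.3 equiv), imidazole (2.5 equiv), DMF, 23 °C
Reagents that add atoms: tert-butyldimethylsilyl chloride, CC(C)(C)[Si](C)(C)Cl
Why: Silyl ether formation masks the carbinol so that the aryllithium of step 6 is not quenched, and no bond to the stereocentre is broken.

Step 6
Reactants: 3 (3-bromo-2,6-dimethoxyphenoxy)(tert-butyl)dimethylsilane; 8 (S)-3-[(tert-butyldimethylsilyl)oxy]-3-(3,4-dimethoxyphenyl)-N-methoxy-N-methylpropanamide
Product: 11 (S)-3-[(tert-butyldimethylsilyl)oxy]-1-[3-[(tert-butyldimethylsilyl)oxy]-2,4-dimethoxyphenyl]-3-(3,4-dimethoxyphenyl)propan-1-one, via aryllithium 9 (not isolated), via lithium hemiaminal chelate 10 (not isolated)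
Conditions: 3 (1.3 equiv), n-BuLi (1.25 equiv), THF, −78 °C, 30 min; then 8 (1.0 equiv), −78 °C to −40 °C; aq. NH4Cl
Reagents that add atoms: n-butyllithium, [Li]CCCC (its lithium stands in 9 and 10 only; no atom of it remains in 11)
Why: Bromine–lithium exchange gives aryllithium 9, which adds once to the Weinreb amide because chelate 10 survives until the aqueous quench (Weinreb ketone synthesis); the lithium is meta to the silyloxy group, so no retro-Brook shift can occur, and the stereocentre is remote from the reacting carbonyl.

Step 7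
Reactants: 11 (S)-3-[(tert-butyldimethylsilyl)oxy]-1-[3-[(tert-butyldimethylsilyl)oxy]-2,4-dimethoxyphenyl]-3-(3,4-dimethoxyphenyl)propan-1-one
Product: 12 (S)-3-hydroxy-1-(3-hydroxy-2,4-dimethoxyphenyl)-3-(3,4-dimethoxyphenyl)propan-1-one
Conditions: Bu4NF/AcOH (1:1, 4 equiv), THF, 0 °C to 23 °C; pH 7 buffer
Reagents that add atoms: none
Why: Fluoride-induced cleavage of both silyl ethers, buffered with acetic acid so that the β-hydroxy ketone should neither eliminate to the chalcone nor undergo retro-aldol cleavage; the carbinol C–O bond is not broken, so the S configuration is kept.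

Step 8
Reactants: 12 (S)-3-hydroxy-1-(3-hydroxy-2,4-dimethoxyphenyl)-3-(3,4-dimethoxyphenyl)propan-1-one
Product: 15 (2S)-2-(3,4-dimethoxyphenyl)-6-hydroxy-5,7-dimethoxy-2,3-dihydro-4H-chromen-4-one, via phenoxenium cation 13 (not isolated), via 8a-H cyclohexadienone 14 (not isolated)
Conditions: undivided cell, graphite anode, Pt cathode, Bu4NBF4 (0.1 M), 2,6-lutidine (2 equiv), HFIP/CH2Cl2 (1:4), 5 mM in 12, anode held at the first phenol wave (set by cyclic voltammetry), 2.0 F/mol, 0 °C; pH 7 phosphate work-up
Reagents that add atoms: none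
Why: Proposed new method: the C6 phenol, whose first anodic wave should lie well below that of the veratryl ring, loses two electrons and one proton to give phenoxenium ion 13 with its charge on C5, C7 and C8a; the carbinol oxygen captures the hydrogen-bearing terminus C8a to give dienone 14, and loss of the C8a proton rearomatises ring A to 15 while hydrogen is evolved at the cathode. The closest known reaction types are anodic and hypervalent-iodine oxidations of para-unsubstituted phenols with alcohol capture at the para carbon, and anodic dehydrogenative phenol couplings in hexafluoroisopropanol media, none of which closes a chromanone ring through a ketone tether at the adjacent carbon. Ring C closes in a six-membered mode, formally 6-exo-trig onto the C8=C8a bond of the oxidised ring, with the geometry of a six-membered Friedel–Crafts closure of reversed polarity. No stereocentre is formed, and C2 should keep its S configuration because the C2–O bond is never broken and the lutidine-buffered, weakly ionising medium disfavours benzylic ionisation and retro-oxa-Michael opening. The step needs chemoselectivity for ring A over ring B (secured by the free phenol and potential control), site selectivity for C8a over the methoxy-bearing C5 that the tether can also reach (capture there gives an ortho-quinone monoketal that cannot aromatise and should ionise back, so the manifold drains through C8a), and protection of the more electron-rich product from a second oxidation (charge limited to 2.0 F/mol, high dilution, hydrogen bonding of HFIP to O1 and the C4 carbonyl).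

**Compound list**

1 | 2,6-dimethoxyphenol | COc1cccc(OC)c1O | starting material
2 | tert-butyl(2,6-dimethoxyphenoxy)dimethylsilane | COc1cccc(OC)c1O[Si](C)(C)C(C)(C)C | intermediate
3 | (3-bromo-2,6-dimethoxyphenoxy)(tert-butyl)dimethylsilane | COc1ccc(Br)c(OC)c1O[Si](C)(C)C(C)(C)C | intermediate
4 | ethyl 3-(3,4-dimethoxyphenyl)-3-oxopropanoate | CCOC(=O)CC(=O)c1ccc(OC)c(OC)c1 | starting material
5 | ethyl (S)-3-(3,4-dimethoxyphenyl)-3-hydroxypropanoate | CCOC(=O)C[C@H](O)c1ccc(OC)c(OC)c1 | intermediate
6 | N,O-dimethylhydroxylamine hydrochloride | Cl.CNOC | starting material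
7 | (S)-3-(3,4-dimethoxyphenyl)-3-hydroxy-N-methoxy-N-methylpropanamide | CON(C)C(=O)C[C@H](O)c1ccc(OC)c(OC)c1 | intermediate
8 | (S)-3-[(tert-butyldimethylsilyl)oxy]-3-(3,4-dimethoxyphenyl)-N-methoxy-N-methylpropanamide | CON(C)C(=O)C[C@H](O[Si](C)(C)C(C)(C)C)c1ccc(OC)c(OC)c1 | intermediate
9 | [3-[(tert-butyldimethylsilyl)oxy]-2,4-dimethoxyphenyl]lithium (aryllithium; not isolated) | [Li]c1ccc(OC)c(O[Si](C)(C)C(C)(C)C)c1OC | intermediate
10 | lithium (3S)-3-[(tert-butyldimethylsilyl)oxy]-1-[3-[(tert-butyldimethylsilyl)oxy]-2,4-dimethoxyphenyl]-3-(3,4-dimethoxyphenyl)-1-[methoxy(methyl)amino]propan-1-olate (hemiaminal chelate; C1 not defined; not isolated) | [Li]OC(C[C@H](O[Si](C)(C)C(C)(C)C)c1ccc(OC)c(OC)c1)(N(C)OC)c1ccc(OC)c(O[Si](C)(C)C(C)(C)C)c1OC | intermediate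
11 | (S)-3-[(tert-butyldimethylsilyl)oxy]-1-[3-[(tert-butyldimethylsilyl)oxy]-2,4-dimethoxyphenyl]-3-(3,4-dimethoxyphenyl)propan-1-one | COc1ccc([C@@H](O[Si](C)(C)C(C)(C)C)CC(=O)c2ccc(OC)c(O[Si](C)(C)C(C)(C)C)c2OC)cc1OC | intermediate
12 | (S)-3-hydroxy-1-(3-hydroxy-2,4-dimethoxyphenyl)-3-(3,4-dimethoxyphenyl)propan-1-one | COc1ccc([C@@H](O)CC(=O)c2ccc(OC)c(O)c2OC)cc1OC | intermediate
13 | phenoxenium cation of 12, written with the charge at C8a (S carbinol; not isolated) | COC1=C(C(=O)C[C@H](O)c2ccc(OC)c(OC)c2)[CH+]C=C(OC)C1=O | intermediate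
14 | (2S)-2-(3,4-dimethoxyphenyl)-5,7-dimethoxy-2,3-dihydro-4H-chromene-4,6(8aH)-dione (C8a not defined; not isolated) | COC1=C2C(=O)C[C@@H](c3ccc(OC)c(OC)c3)OC2C=C(OC)C1=O | intermediate
15 | (2S)-2-(3,4-dimethoxyphenyl)-6-hydroxy-5,7-dimethoxy-2,3-dihydro-4H-chromen-4-one [(2S)-6-hydroxy-5,7,3',4'-tetramethoxyflavanone] | COc1ccc([C@@H]2CC(=O)c3c(cc(OC)c(O)c3OC)O2)cc1OC | target

**Step count**

Total: 8 steps. Longest linear sequence: 6 steps (steps 3 to 8, from 4).

**Steps most likely to fail**

1. Step 8 (proposed new method). The product is a para-alkoxyphenol and may be oxidised a second time, leading to quinone formation with opening of ring C. Phenoxyl radicals may also dimerise at the para carbon before the second electron is removed, ring B may be oxidised with fragmentation of the side chain, and anodically generated acid may ionise the benzylic carbon and erode the configuration.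
Fallback by known chemistry, in which C2 is set by conjugate addition instead of being carried through an oxidation. It sets out from 1 and rejoins the route at 15. Teuber oxidation of 1 with (KSO3)2NO in aqueous KH2PO4/acetone should give 2,6-dimethoxy-1,4-benzoquinone F1. Reduction with Na2S2O4 (EtOAc/water) gives 2,6-dimethoxybenzene-1,4-diol F2. Friedel–Crafts acetylation (AcOH, BF3·OEt2, 90 °C) at the only open position type gives 1-(3,6-dihydroxy-2,4-dimethoxyphenyl)ethanone F3. Benzylation of the non-chelated hydroxyl (BnBr, K2CO3, acetone, reflux) gives 1-[3-(benzyloxy)-6-hydroxy-2,4-dimethoxyphenyl]ethanone F4. Condensation with N,N-dimethylformamide dimethyl acetal (toluene, 100 °C) gives (E)-1-[3-(benzyloxy)-6-hydroxy-2,4-dimethoxyphenyl]-3-(dimethylamino)prop-2-en-1-one F5, which closes with HCl in CH2Cl2 to 6-(benzyloxy)-5,7-dimethoxy-4H-chromen-4-one F6. Asymmetric conjugate addition of 3,4-dimethoxyphenylboronic acid (Pd(OCOCF3)2, (R)-t-BuPyOx, NH4PF6, water, ClCH2CH2Cl, 60 °C) should give (S)-6-(benzyloxy)-2-(3,4-dimethoxyphenyl)-5,7-dimethoxychroman-4-one F7. The R ligand is chosen as the antipode expected to deliver 2S by the facial sense known for cyclic enones, and the hand is confirmed by chiral HPLC against the racemate. Hydrogenolysis of the benzyl ether (H2, Pd/C, EtOAc, 23 °C) then gives 15.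

2. Step 6. The ortho-substituted aryllithium may deprotonate the amide at the α-carbon instead of adding, after which silanolate is lost by β-elimination; incomplete bromine–lithium exchange would also leave butyllithium to attack the amide.
Fallback that replaces acyl substitution by aldehyde addition and oxidation. It sets out from 8 and rejoins at 11. Reduction of 8 with i-Bu2AlH (THF, −78 °C) gives (S)-3-[(tert-butyldimethylsilyl)oxy]-3-(3,4-dimethoxyphenyl)propanal F8. Aryllithium 9, made from 3 as in step 6, adds to this far more electrophilic carbonyl at −78 °C to give (3S)-3-[(tert-butyldimethylsilyl)oxy]-1-[3-[(tert-butyldimethylsilyl)oxy]-2,4-dimethoxyphenyl]-3-(3,4-dimethoxyphenyl)propan-1-ol F9 as a mixture at C1. Oxidation with Dess–Martin periodinane (NaHCO3, CH2Cl2, 0 °C) removes the new centre and gives 11.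

3. Step 7. The slow cleavage of the secondary silyl ether may force long exposure to fluoride, during which β-elimination to the chalcone, retro-aldol cleavage or partial racemisation through benzylic ionisation can set in.
Fallback that avoids a silyl group on the carbinol altogether. It sets out from 7 (with 9 made from 3) and rejoins at 12. The hydroxyl of 7 is deprotonated in the flask with iPrMgCl (1.0 equiv, THF, −40 °C) to the chloromagnesium alkoxide of 7 F10. Addition of aryllithium 9 (1.5 equiv, −78 °C to −20 °C) and aqueous NH4Cl should give (S)-1-[3-[(tert-butyldimethylsilyl)oxy]-2,4-dimethoxyphenyl]-3-(3,4-dimethoxyphenyl)-3-hydroxypropan-1-one F11. Only the aryl silyl ether then has to be removed, which KHF2 in MeOH at 23 °C does selectively and near neutrality, giving 12.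

**Further compounds**

F1 | step 8 | 2,6-dimethoxy-1,4-benzoquinone | COC1=CC(=O)C=C(OC)C1=O
F2 | step 8 | 2,6-dimethoxybenzene-1,4-diol | COc1cc(O)cc(OC)c1O
F3 | step 8 | 1-(3,6-dihydroxy-2,4-dimethoxyphenyl)ethanone | CC(=O)c1c(O)cc(OC)c(O)c1OC
F4 | step 8 | 1-[3-(benzyloxy)-6-hydroxy-2,4-dimethoxyphenyl]ethanone | CC(=O)c1c(O)cc(OC)c(OCc2ccccc2)c1OC
F5 | step 8 | (E)-1-[3-(benzyloxy)-6-hydroxy-2,4-dimethoxyphenyl]-3-(dimethylamino)prop-2-en-1-one | CN(C)/C=C/C(=O)c1c(O)cc(OC)c(OCc2ccccc2)c1OC
F6 | step 8 | 6-(benzyloxy)-5,7-dimethoxy-4H-chromen-4-one | COc1cc2occc(=O)c2c(OC)c1OCc1ccccc1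
F7 | step 8 | (S)-6-(benzyloxy)-2-(3,4-dimethoxyphenyl)-5,7-dimethoxychroman-4-one | COc1ccc([C@@H]2CC(=O)c3c(cc(OC)c(OCc4ccccc4)c3OC)O2)cc1OC
F8 | step 6 | (S)-3-[(tert-butyldimethylsilyl)oxy]-3-(3,4-dimethoxyphenyl)propanal | O=CC[C@H](O[Si](C)(C)C(C)(C)C)c1ccc(OC)c(OC)c1
F9 | step 6 | (3S)-3-[(tert-butyldimethylsilyl)oxy]-1-[3-[(tert-butyldimethylsilyl)oxy]-2,4-dimethoxyphenyl]-3-(3,4-dimethoxyphenyl)propan-1-ol (mixture at C1) | COc1ccc([C@@H](O[Si](C)(C)C(C)(C)C)CC(O)c2ccc(OC)c(O[Si](C)(C)C(C)(C)C)c2OC)cc1OC
F10 | step 7 | chloromagnesium alkoxide of 7 | CON(C)C(=O)C[C@H](O[Mg]Cl)c1ccc(OC)c(OC)c1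
F11 | step 7 | (S)-1-[3-[(tert-butyldimethylsilyl)oxy]-2,4-dimethoxyphenyl]-3-(3,4-dimethoxyphenyl)-3-hydroxypropan-1-one | COc1ccc([C@@H](O)CC(=O)c2ccc(OC)c(O[Si](C)(C)C(C)(C)C)c2OC)cc1OC
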